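The data were generated by integration on assumed constants, noise included.

Intermediate and target together cannot exceed the charge of solid substrate, and that bounds the late part of this flask.

| flask | solid substrate | remark | time |
|---|---|---|---|
| eta | 1.5 M | the very flask that is asked about, followed so far |  |
| epsilon | 1 M | run made earlier |  |
| flask | 1.5 M |  | 15 d |

| run | time / d | intermediate / % | target / % | solid substrate / % |
|---|---|---|---|---|
| eta | 0.208 | 8.0 | 0.7 | 48.4 |
| eta | 0.333 | 8.8 | 2.5 | 30.8 |
| eta | 0.625 | 19.3 | 9.0 | 0 |
| eta | 1.04 | 17.1 | 23.6 | 0 |
| eta | 1.67 | 8.3 | 34.9 | 0.2 |
| eta | 2.50 | 4.4 | 39.5 | 0 |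
| epsilon | 0.500 | 17.2 | 8.8 | 1.0 |
| epsilon | 0.833 | 19.8 | 21.1 | 0.4 |
| epsilon | 1.25 | 12.4 | 28.3 | 0.7 |
| epsilon | 2.00 | 7.7 | 39.0 | 0 |
| epsilon | 4.00 | 5.0 | 44.1 | 0.4 |
| epsilon | 6.00 | 7.4 | 50.1 | 0.5 |

(scatter of a reading: 1 percentage point)
- as a solid, counted per litre of solution: solid substrate
- the numbers in the tables scatter with a standard deviation of 1 percentage point
- what may be going on: intermediate <-> isomer of the product; solid substrate <-> starting material; intermediate <-> target; starting material <-> dormant form; starting material -> intermediate
- at the start none of the solid substrate is in solution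
- the best time, 15 d at the latest, for intermediate
- the amount of intermediate, in percent of the solid substrate charged, at that time
- earliest time at which at least nineteen twentieths of that best amount are there, in d
- latest time at which they still are, in d

In eta, the asked flask followed so far, the solid substrate reads 0% at 0.625 d, and intermediate reads 19.3% there, then falls. But in epsilon intermediate reads 5.0% at 4.00 d and 7.4% at 6.00 d, so you must ask whether a second rise could pass the first before 15 d. In the latest readings intermediate stands at a small fraction of target. Call f, the follow ratio, the late intermediate divided by the late target. Pooling the last eta reading and the last two of epsilon gives a reading of f = 0.126. If f holds to the end, the two species can share the whole charge at most, which puts intermediate at f/(1+f) = 11.2%. That is below the early reading, so I commit to the early maximum, between 0.333 d and 1.04 d.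

The forecast gives 20.5% at 0.75 d, with a window from 0.61 d to 0.92 d and a late level “below the early peak”.

The flask gives 19.1% at 0.725 d, and the window runs from 0.599 d to 0.888 d.

    intermediate ⇌ isomer of the product (K = 3.00, k = 9.59 × 10⁻⁶ /s)
    solid substrate ⇌ starting material, rate k2*(cs2 - [starting material]) while solid is left; crystals form when [starting material] > cs2 (solubility = 1.20 M, k = 4.96 × 10⁻⁵ /s)
    intermediate ⇌ target (K = 9.40, k = 2.14 × 10⁻⁵ /s)
    starting material ⇌ dormant form (K = 5.40, k = 1.20 × 10⁻⁵ /s)
    starting material → intermediate (k = 1.59 × 10⁻⁵ /s)

The forward half-life of intermediate towards the isomer of the product is 0.84 d, short against 15 d, and its forward use towards target is 2.2 times faster. At 15.0 d this flask holds 7.09% intermediate, below the 11.2% reckoned from f, with intermediate over target at 0.113 against the f read earlier. The same flask read at 10 d has that ratio at 0.120, with 6.83% intermediate.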